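## Retrosynthetic overview

1. The target comes from a silyl-protected carbinol by desilylation and Dess–Martin oxidation. Its vinyl oxirane (last ring) comes from a site- and face-selective chiral-dioxirane epoxidation of a 5,6-cis-disubstituted cyclohexa-1,3-diene.
2. The cyclohexadiene (second ring) comes from thermal disrotatory 6π-electrocyclization of an (E,Z,E)-triene, with separation of the two ring diastereomers. The triene is made in the key Suzuki–Miyaura coupling of a pyranonyl (E)-alkenylboronate with a (Z)-2-iodotriene.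
3. The alkenylboronate comes from the pyranone ring (first ring: dianion formylation, lactonisation, O-methylation) by nickel/aluminium C6–H alkenylation with a silylpropyne, iododesilylation and borylation.
4. The (Z)-iodotriene comes from Zhao olefination of a dienal. The dienal comes from Negishi coupling of an alkenylzirconocene with (E)-3-iodo-2-methylprop-2-en-1-ol; both side-chain stereocentres come from a Marshall propargylation of propanal.

Assumption: the target is taken exactly as drawn in the SMILES, i.e. (1R,4R,5R,6S) in the 7-oxabicyclo[4.1.0]hept-2-ene core and (2E,4R) in the side chain, and all numbered starting materials are taken as commercially available.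

## Route

Step 1
Reactants: 1 ethyl propanoate (two molecules)
Product: 2 ethyl 2-methyl-3-oxopentanoate
Conditions: NaH (1.1 equiv), cat. EtOH, THF, reflux; AcOH
Reagents that add atoms: none
Why: Claisen self-condensation, made irreversible by deprotonation of the β-keto ester formed; the α-carbon is a racemic, later planar centre, so no stereocontrol is needed.

Step 2
Reactants: 2 ethyl 2-methyl-3-oxopentanoate; 3 N-methoxy-N-methylformamide
Product: 5 ethyl 2,4-dimethyl-3,5-dioxopentanoate, via dilithium dianion 4 (not isolated)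
Conditions: LiN(i-Pr)2 (2.2 equiv), THF, −78 → 0 °C; 3, −78 °C; aq. HCl
Reagents that add atoms: none
Why: Weiler dianion γ-acylation, in which the more reactive γ-carbanion of 4 attacks the Weinreb formamide and the chelated tetrahedral adduct survives until work-up, preventing double addition and proton exchange; both stereocentres of 5 become sp2 in step 3.

Step 3
Reactants: 5 ethyl 2,4-dimethyl-3,5-dioxopentanoate
Product: 6 4-hydroxy-3,5-dimethyl-2H-pyran-2-one
Conditions: DBU (1.5 equiv), PhMe, 80 °C; aq. HCl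
Reagents that add atoms: none
Why: Base-mediated lactonisation of the hydroxymethylene enol oxygen onto the ester (the classical triketide to 4-hydroxy-2-pyranone cyclisation) with loss of ethanol forms the heteroaromatic ring; no stereocentre remains.

Step 4
Reactants: 6 4-hydroxy-3,5-dimethyl-2H-pyran-2-one
Product: 7 2-methoxy-3,5-dimethyl-4H-pyran-4-one
Conditions: MeOTf (1.1 equiv), CH2Cl2, 0 °C → rt; aq. NaHCO3
Reagents that add atoms: methyl trifluoromethanesulfonate COS(=O)(=O)C(F)(F)F
Why: Hard-electrophile O-methylation of the neutral hydroxypyranone at the lactone carbonyl oxygen, followed by loss of the 4-OH proton, gives the α-methoxy-γ-pyranone regioisomer (Beak-type methylation of 4-hydroxy-2-pyranones).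

Step 5
Reactants: 7 2-methoxy-3,5-dimethyl-4H-pyran-4-one; 8 trimethyl(prop-1-yn-1-yl)silane
Product: 9 2-methoxy-3,5-dimethyl-6-[(1E)-1-(trimethylsilyl)prop-1-en-2-yl]-4H-pyran-4-one
Conditions: Ni(cod)2 (10 mol %), P(i-Pr)3 (20 mol %), AlMe3 (20 mol %), PhMe, 80 °C
Reagents that add atoms: none
Why: Proposed new method: nickel/aluminium-cooperative C6–H alkenylation of a 4-pyranone by alkyne hydroheteroarylation, in which AlMe3 binds the pyranone carbonyl (acidifying the vinylogous-formate C6–H and lowering the ring LUMO), alkyne-bound zerovalent nickel transfers this hydrogen to the silyl-bearing alkyne carbon (ligand-to-ligand hydrogen transfer) and reductive elimination forms the pyranonyl–alkenyl bond, so that syn addition gives the E alkene and sterics place the pyranonyl group on the methyl-bearing carbon; the closest known reaction type is the Nakao–Hiyama nickel/Lewis acid alkenylation of 2-pyridones, pyridines and azoles with internal alkynes.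

Step 6
Reactants: 9 2-methoxy-3,5-dimethyl-6-[(1E)-1-(trimethylsilyl)prop-1-en-2-yl]-4H-pyran-4-one
Product: 10 6-[(1E)-1-iodoprop-1-en-2-yl]-2-methoxy-3,5-dimethyl-4H-pyran-4-one
Conditions: N-iodosuccinimide (1.3 equiv), (CF3)2CHOH, 0 °C
Reagents that add atoms: N-iodosuccinimide O=C1CCC(=O)N1I
Why: Electrophilic ipso-iododesilylation, in which iodonium attack at the silyl-bearing carbon gives a β-silyl-stabilised cation that loses silicon with retention, so the E geometry is kept.

Step 7
Reactants: 10 6-[(1E)-1-iodoprop-1-en-2-yl]-2-methoxy-3,5-dimethyl-4H-pyran-4-one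
Product: 11 2-methoxy-3,5-dimethyl-6-[(1E)-1-(4,4,5,5-tetramethyl-1,3,2-dioxaborolan-2-yl)prop-1-en-2-yl]-4H-pyran-4-one
Conditions: B2pin2 (1.1 equiv), PdCl2(PPh3)2 (3 mol %), PPh3 (6 mol %), KOPh (1.5 equiv), PhMe, 50 °C
Reagents that add atoms: bis(pinacolato)diboron CC1(C)OB(OC1(C)C)B1OC(C)(C)C(C)(C)O1
Why: Miyaura borylation of an alkenyl iodide (oxidative addition to zerovalent palladium, phenoxide-assisted transmetalation with B2pin2, reductive elimination) proceeds with retention of the E geometry.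

Step 8
Reactants: 12 (2S)-but-3-yn-2-ol
Product: 13 (2S)-but-3-yn-2-yl methanesulfonate
Conditions: MsCl (1.2 equiv), Et3N (1.5 equiv), CH2Cl2, −78 → 0 °C
Reagents that add atoms: methanesulfonyl chloride CS(=O)(=O)Cl
Why: Sulfonylation takes place at oxygen only, so the S configuration of the carbinol carbon is retained in the propargylic mesylate.

Step 9
Reactants: 13 (2S)-but-3-yn-2-yl methanesulfonate; 14 propanal
Product: 16 (3S,4R)-4-methylhex-5-yn-3-ol, via allenylzinc mesylate 15 (not isolated)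
Conditions: Pd(OAc)2 (5 mol %), PPh3 (5 mol %), Et2Zn (3 equiv), THF, −78 → −20 °C; aq. NH4Cl
Reagents that add atoms: none
Why: Marshall propargylation, in which zerovalent palladium ionises the mesylate in an anti SN2' sense, Et2Zn transmetalates the allenylpalladium to the configurationally defined allenylzinc 15, and 15 adds to propanal through a cyclic SE2' transition state; this sets the methyl-bearing carbon as R by chirality transfer from the S mesylate and the carbinol carbon as S (anti adduct).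

Step 10
Reactants: 16 (3S,4R)-4-methylhex-5-yn-3-ol
Product: 17 tert-butyl(dimethyl){[(3S,4R)-4-methylhex-5-yn-3-yl]oxy}silane
Conditions: TBSOTf (1.2 equiv), 2,6-lutidine (1.5 equiv), CH2Cl2, −78 → 0 °C
Reagents that add atoms: tert-butyldimethylsilyl trifluoromethanesulfonate CC(C)(C)[Si](C)(C)OS(=O)(=O)C(F)(F)F
Why: Silyl ether formation with a silyl triflate and a hindered pyridine base protects the secondary alcohol without touching either stereocentre.

Step 11
Reactants: 17 tert-butyl(dimethyl){[(3S,4R)-4-methylhex-5-yn-3-yl]oxy}silane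
Product: 19 tert-butyl(dimethyl){[(3S,4R)-4-methylhept-5-yn-3-yl]oxy}silane, via lithium acetylide 18 (not isolated)
Conditions: n-BuLi (1.1 equiv), THF, −78 °C; MeI (1.5 equiv), −78 °C → rt
Reagents that add atoms: iodomethane CI
Why: Deprotonation of the terminal alkyne and SN2 methylation of the lithium acetylide; the stereocentres are remote from the reacting carbon.

Step 12
Reactants: 20 prop-2-yn-1-ol
Product: 22 (2E)-3-iodo-2-methylprop-2-en-1-ol, via alkenylalane 21 (not isolated)
Conditions: AlMe3 (3 equiv), Cp2ZrCl2 (25 mol %), CH2Cl2, 0 °C → rt; I2 (1.2 equiv), THF, −30 → 0 °C; aq. K2CO3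
Reagents that add atoms: trimethylaluminium C[Al](C)C; iodine II
Why: Negishi zirconium-catalysed carboalumination adds methyl and aluminium syn across the alkyne with methyl on the internal carbon, and iodinolysis of the alkenyl–aluminium bond with retention gives the E iodoalkene.

Step 13
Reactants: 19 tert-butyl(dimethyl){[(3S,4R)-4-methylhept-5-yn-3-yl]oxy}silane; 22 (2E)-3-iodo-2-methylprop-2-en-1-ol
Product: 25 (2E,4E,6R,7S)-7-{[tert-butyl(dimethyl)silyl]oxy}-2,4,6-trimethylnona-2,4-dien-1-ol, via alkenylzirconocene chloride 23 (not isolated), via alkenylzinc chloride 24 (not isolated)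
Conditions: Cp2Zr(H)Cl (1.5 equiv), THF, 50 °C; ZnCl2 (1.5 equiv), 0 °C; 22 (1.2 equiv), Pd(PPh3)4 (5 mol %), rt
Reagents that add atoms: none
Why: Hydrozirconation adds Zr–H syn and, after equilibration, places zirconium on the less hindered methyl-bearing alkyne carbon; transmetalation to zinc and Negishi coupling under zerovalent palladium then join the two alkenyl carbons with retention at both, giving the (2E,4E)-dienol (the free hydroxyl is tolerated by the alkenylzinc coupling).

Step 14
Reactants: 25 (2E,4E,6R,7S)-7-{[tert-butyl(dimethyl)silyl]oxy}-2,4,6-trimethylnona-2,4-dien-1-ol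
Product: 26 (2E,4E,6R,7S)-7-{[tert-butyl(dimethyl)silyl]oxy}-2,4,6-trimethylnona-2,4-dienal
Conditions: MnO2 (20 equiv), CH2Cl2, rt
Reagents that add atoms: none
Why: MnO2 oxidises the allylic alcohol selectively to the dienal under neutral conditions that leave the silyl ether and the allylic methyl stereocentre untouched.

Step 15
Reactants: 27 iodoethane
Product: 28 ethyltriphenylphosphonium iodide
Conditions: PPh3 (1.0 equiv), PhMe, reflux
Reagents that add atoms: triphenylphosphine c1ccc(cc1)P(c1ccccc1)c1ccccc1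
Why: SN2 quaternisation of triphenylphosphine by the primary iodide gives the phosphonium salt.

Step 16
Reactants: 26 (2E,4E,6R,7S)-7-{[tert-butyl(dimethyl)silyl]oxy}-2,4,6-trimethylnona-2,4-dienal; 28 ethyltriphenylphosphonium iodide
Product: 32 tert-butyl{[(3S,4R,5E,7E,9Z)-10-iodo-4,6,8-trimethylundeca-5,7,9-trien-3-yl]oxy}dimethylsilane, via ethylidenetriphenylphosphorane 29 (not isolated), via (1-iodoethyl)triphenylphosphonium iodide 30 (not isolated), via (1-iodoethylidene)triphenylphosphorane 31 (not isolated)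
Conditions: 28 (2.0 equiv), n-BuLi, THF, 0 °C → rt; I2, −78 °C; NaN(SiMe3)2, −78 → −20 °C; then 26, −78 °C → rt
Reagents that add atoms: iodine II
Why: Zhao olefination, in which the α-iodo ylide 31 (made by iodination of ylide 29 and deprotonation of 30) reacts with the aldehyde under kinetic control to give the (Z)-2-iodoalkene (chain and iodine cis), the geometry later needed for ring closure.

Step 17
Reactants: 32 tert-butyl{[(3S,4R,5E,7E,9Z)-10-iodo-4,6,8-trimethylundeca-5,7,9-trien-3-yl]oxy}dimethylsilane; 11 2-methoxy-3,5-dimethyl-6-[(1E)-1-(4,4,5,5-tetramethyl-1,3,2-dioxaborolan-2-yl)prop-1-en-2-yl]-4H-pyran-4-one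
Product: 34 6-[(1R,6S)-6-[(2E,4R,5S)-5-{[tert-butyl(dimethyl)silyl]oxy}-4-methylhept-2-en-2-yl]-1,3,5-trimethylcyclohexa-2,4-dien-1-yl]-2-methoxy-3,5-dimethyl-4H-pyran-4-one, via tetraene 33 (not isolated)
Conditions: Pd(PPh3)4 (10 mol %), TlOEt (1.8 equiv), THF/H2O 3:1, rt, dark; then PhMe, 80 °C; preparative HPLC (silica, hexane/EtOAc)
Reagents that add atoms: none
Why: Suzuki–Miyaura coupling joins the iodine-bearing carbon of 32 to the boron-bearing carbon of 11 with retention at both alkenes, and the resulting (E,Z,E)-triene unit of 33 undergoes thermal disrotatory 6π-electrocyclization that places the two outward groups (pyranonyl and side chain) cis, which sets the relative configuration of the quaternary and the adjacent tertiary ring carbon; the remote side-chain centres exert almost no facial bias, so the two disrotatory senses are used about equally and 34, the (1R,6S) isomer, is obtained pure (at most about half of the cyclised material) by preparative HPLC separation from its (1S,6R) ring diastereomer.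

Step 18
Reactants: 34 6-[(1R,6S)-6-[(2E,4R,5S)-5-{[tert-butyl(dimethyl)silyl]oxy}-4-methylhept-2-en-2-yl]-1,3,5-trimethylcyclohexa-2,4-dien-1-yl]-2-methoxy-3,5-dimethyl-4H-pyran-4-one
Product: 35 6-[(1R,4R,5R,6S)-5-[(2E,4R,5S)-5-{[tert-butyl(dimethyl)silyl]oxy}-4-methylhept-2-en-2-yl]-2,4,6-trimethyl-7-oxabicyclo[4.1.0]hept-2-en-4-yl]-2-methoxy-3,5-dimethyl-4H-pyran-4-one
Conditions: D-fructose-derived Shi ketone (30 mol %), KHSO5 (as 2KHSO5·KHSO4·K2SO4, 1.2 equiv), K2CO3, Bu4NHSO4 (5 mol %), MeCN/CH2(OMe)2/aq. Na2B4O7 buffer pH 10.5, −10 → 0 °C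
Reagents that add atoms: potassium peroxymonosulfate [K+].[O-]S(=O)(=O)OO
Why: Shi asymmetric epoxidation, a reaction type known to mono-epoxidise conjugated dienes to vinyl oxiranes; the chiral dioxirane attacks the diene double bond next to the tertiary ring carbon on the face anti to both the cis-disposed side chain and pyranonyl group (substrate control), and the spiro transition-state model for this ketone, by analogy with 1-phenylcyclohexene, predicts the same face, so both oxirane carbons are set in a matched sense; the ring alkene next to the quaternary carbon and the side-chain alkene flanked by two branched carbons and the bulky silyl ether are shielded, and the buffered basic medium preserves the vinyl oxirane.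

Step 19
Reactants: 35 6-[(1R,4R,5R,6S)-5-[(2E,4R,5S)-5-{[tert-butyl(dimethyl)silyl]oxy}-4-methylhept-2-en-2-yl]-2,4,6-trimethyl-7-oxabicyclo[4.1.0]hept-2-en-4-yl]-2-methoxy-3,5-dimethyl-4H-pyran-4-one
Product: 36 6-[(1R,4R,5R,6S)-5-[(2E,4R,5S)-5-hydroxy-4-methylhept-2-en-2-yl]-2,4,6-trimethyl-7-oxabicyclo[4.1.0]hept-2-en-4-yl]-2-methoxy-3,5-dimethyl-4H-pyran-4-one
Conditions: Bu4NF (3 equiv), THF, 0 °C → rt
Reagents that add atoms: none
Why: Fluoride cleaves the Si–O bond (desilylation) under non-acidic conditions that the vinyl oxirane and the methoxypyranone tolerate; no stereocentre is affected.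

Step 20
Reactants: 36 6-[(1R,4R,5R,6S)-5-[(2E,4R,5S)-5-hydroxy-4-methylhept-2-en-2-yl]-2,4,6-trimethyl-7-oxabicyclo[4.1.0]hept-2-en-4-yl]-2-methoxy-3,5-dimethyl-4H-pyran-4-one
Product: 37 2-methoxy-3,5-dimethyl-6-[(1R,4R,5R,6S)-2,4,6-trimethyl-5-[(2E,4R)-4-methyl-5-oxohept-2-en-2-yl]-7-oxabicyclo[4.1.0]hept-2-en-4-yl]-4H-pyran-4-one
Conditions: Dess–Martin periodinane (1.5 equiv), NaHCO3 (5 equiv), CH2Cl2, 0 °C → rt
Reagents that add atoms: none
Why: Dess–Martin oxidation under buffered, non-enolising conditions converts the carbinol into the ethyl ketone without epimerising the adjacent methyl-bearing centre or moving the β,γ-double bond into conjugation.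

## Compound list

1 | ethyl propanoate | CCC(=O)OCC | starting material
2 | ethyl 2-methyl-3-oxopentanoate (racemic) | CCC(=O)C(C)C(=O)OCC | intermediate
3 | N-methoxy-N-methylformamide | CON(C)C=O | starting material
4 | dilithium dianion of 2 (dilithium 1-ethoxy-2-methylpenta-1,3-diene-1,3-diolate) | [Li+].[Li+].CCOC([O-])=C(C)C([O-])=CC | intermediate
5 | ethyl 2,4-dimethyl-3,5-dioxopentanoate (stereoisomer and enol mixture) | CCOC(=O)C(C)C(=O)C(C)C=O | intermediate
6 | 4-hydroxy-3,5-dimethyl-2H-pyran-2-one | CC1=COC(=O)C(C)=C1O | intermediate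
7 | 2-methoxy-3,5-dimethyl-4H-pyran-4-one | COc1occ(C)c(=O)c1C | intermediate
8 | trimethyl(prop-1-yn-1-yl)silane | CC#C[Si](C)(C)C | starting material
9 | 2-methoxy-3,5-dimethyl-6-[(1E)-1-(trimethylsilyl)prop-1-en-2-yl]-4H-pyran-4-one | COc1oc(/C(C)=C/[Si](C)(C)C)c(C)c(=O)c1C | intermediate
10 | 6-[(1E)-1-iodoprop-1-en-2-yl]-2-methoxy-3,5-dimethyl-4H-pyran-4-one | COc1oc(/C(C)=C/I)c(C)c(=O)c1C | intermediate
11 | 2-methoxy-3,5-dimethyl-6-[(1E)-1-(4,4,5,5-tetramethyl-1,3,2-dioxaborolan-2-yl)prop-1-en-2-yl]-4H-pyran-4-one | COc1oc(/C(C)=C/B2OC(C)(C)C(C)(C)O2)c(C)c(=O)c1C | intermediate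
12 | (2S)-but-3-yn-2-ol | C[C@H](O)C#C | starting material
13 | (2S)-but-3-yn-2-yl methanesulfonate | C[C@H](OS(C)(=O)=O)C#C | intermediate
14 | propanal | CCC=O | starting material
15 | (M)-buta-1,2-dien-1-ylzinc methanesulfonate | [H]C(C)=[C@@]=C([H])[Zn]OS(C)(=O)=O | intermediate
16 | (3S,4R)-4-methylhex-5-yn-3-ol | CC[C@H](O)[C@H](C)C#C | intermediate
17 | tert-butyl(dimethyl){[(3S,4R)-4-methylhex-5-yn-3-yl]oxy}silane | CC[C@H](O[Si](C)(C)C(C)(C)C)[C@H](C)C#C | intermediate
18 | lithium (3R,4S)-4-{[tert-butyl(dimethyl)silyl]oxy}-3-methylhex-1-yn-1-ide | CC[C@H](O[Si](C)(C)C(C)(C)C)[C@H](C)C#C[Li] | intermediate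
19 | tert-butyl(dimethyl){[(3S,4R)-4-methylhept-5-yn-3-yl]oxy}silane | CC[C@H](O[Si](C)(C)C(C)(C)C)[C@H](C)C#CC | intermediate
20 | prop-2-yn-1-ol | OCC#C | starting material
21 | [(1E)-3-(dimethylalumanyloxy)-2-methylprop-1-en-1-yl]dimethylalumane | C[Al](C)/C=C(\C)CO[Al](C)C | intermediate
22 | (2E)-3-iodo-2-methylprop-2-en-1-ol | OC/C(C)=C/I | intermediate
23 | chloro[(2E,4R,5S)-5-{[tert-butyl(dimethyl)silyl]oxy}-4-methylhept-2-en-2-yl]bis(cyclopentadienyl)zirconium (cyclopentadienyl rings drawn σ-bound) | CC[C@H](O[Si](C)(C)C(C)(C)C)[C@H](C)/C=C(\C)[Zr](Cl)(C1C=CC=C1)C1C=CC=C1 | intermediate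
24 | chloro[(2E,4R,5S)-5-{[tert-butyl(dimethyl)silyl]oxy}-4-methylhept-2-en-2-yl]zinc | CC[C@H](O[Si](C)(C)C(C)(C)C)[C@H](C)/C=C(\C)[Zn]Cl | intermediate
25 | (2E,4E,6R,7S)-7-{[tert-butyl(dimethyl)silyl]oxy}-2,4,6-trimethylnona-2,4-dien-1-ol | CC[C@H](O[Si](C)(C)C(C)(C)C)[C@H](C)/C=C(\C)/C=C(\C)CO | intermediate
26 | (2E,4E,6R,7S)-7-{[tert-butyl(dimethyl)silyl]oxy}-2,4,6-trimethylnona-2,4-dienal | CC[C@H](O[Si](C)(C)C(C)(C)C)[C@H](C)/C=C(\C)/C=C(\C)C=O | intermediate
27 | iodoethane | CCI | starting material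
28 | ethyltriphenylphosphonium iodide | CC[P+](c1ccccc1)(c1ccccc1)c1ccccc1.[I-] | intermediate
29 | ethylidenetriphenylphosphorane | CC=P(c1ccccc1)(c1ccccc1)c1ccccc1 | intermediate
30 | (1-iodoethyl)triphenylphosphonium iodide | CC(I)[P+](c1ccccc1)(c1ccccc1)c1ccccc1.[I-] | intermediate
31 | (1-iodoethylidene)triphenylphosphorane | CC(I)=P(c1ccccc1)(c1ccccc1)c1ccccc1 | intermediate
32 | tert-butyl{[(3S,4R,5E,7E,9Z)-10-iodo-4,6,8-trimethylundeca-5,7,9-trien-3-yl]oxy}dimethylsilane | CC[C@H](O[Si](C)(C)C(C)(C)C)[C@H](C)/C=C(\C)/C=C(\C)/C=C(/C)\I | intermediate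
33 | 6-[(2E,4Z,6E,8E,10R,11S)-11-{[tert-butyl(dimethyl)silyl]oxy}-4,6,8,10-tetramethyltrideca-2,4,6,8-tetraen-2-yl]-2-methoxy-3,5-dimethyl-4H-pyran-4-one | CC[C@H](O[Si](C)(C)C(C)(C)C)[C@H](C)/C=C(\C)/C=C(\C)/C=C(/C)\C=C(/C)\c1oc(OC)c(C)c(=O)c1C | intermediate
34 | 6-[(1R,6S)-6-[(2E,4R,5S)-5-{[tert-butyl(dimethyl)silyl]oxy}-4-methylhept-2-en-2-yl]-1,3,5-trimethylcyclohexa-2,4-dien-1-yl]-2-methoxy-3,5-dimethyl-4H-pyran-4-one (pyranonyl and side chain cis) | CC[C@H](O[Si](C)(C)C(C)(C)C)[C@H](C)/C=C(\C)[C@H]1C(C)=CC(C)=C[C@@]1(C)c1oc(OC)c(C)c(=O)c1C | intermediate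
35 | 6-[(1R,4R,5R,6S)-5-[(2E,4R,5S)-5-{[tert-butyl(dimethyl)silyl]oxy}-4-methylhept-2-en-2-yl]-2,4,6-trimethyl-7-oxabicyclo[4.1.0]hept-2-en-4-yl]-2-methoxy-3,5-dimethyl-4H-pyran-4-one | CC[C@H](O[Si](C)(C)C(C)(C)C)[C@H](C)/C=C(\C)[C@H]1[C@]2(C)O[C@@H]2C(C)=C[C@@]1(C)c1oc(OC)c(C)c(=O)c1C | intermediate
36 | 6-[(1R,4R,5R,6S)-5-[(2E,4R,5S)-5-hydroxy-4-methylhept-2-en-2-yl]-2,4,6-trimethyl-7-oxabicyclo[4.1.0]hept-2-en-4-yl]-2-methoxy-3,5-dimethyl-4H-pyran-4-one | CC[C@H](O)[C@H](C)/C=C(\C)[C@H]1[C@]2(C)O[C@@H]2C(C)=C[C@@]1(C)c1oc(OC)c(C)c(=O)c1C | intermediate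
37 | 2-methoxy-3,5-dimethyl-6-[(1R,4R,5R,6S)-2,4,6-trimethyl-5-[(2E,4R)-4-methyl-5-oxohept-2-en-2-yl]-7-oxabicyclo[4.1.0]hept-2-en-4-yl]-4H-pyran-4-one | CCC(=O)[C@H](C)/C=C(\C)[C@H]1[C@]2(C)O[C@@H]2C(C)=C[C@@]1(C)c1oc(OC)c(C)c(=O)c1C | target

## Step count and risks

Total step count: 20.
Longest linear sequence: 11 steps (steps 8, 9, 10, 11, 13, 14, 16, 17, 18, 19, 20; the pyranone branch, steps 1–7 then 17–20, is equally long), i.e. 11/20 = 0.55 of the total.

The three steps most likely to fail:

Step 5 (the proposed new C–H alkenylation). Possible failures are no C–H activation, nickel insertion into a C–O bond of the methoxypyranone, or alkyne oligomerisation. The fallback sets out from 2 (through its dianion 4) and from 32, and comes back to the route at 33. It makes the pyranone–alkene bond by the established aldol condensation of a lithiated 6-ethylpyranone, so that 7–11 and the Suzuki coupling are not needed. Dianion 4 is acylated with N-methoxy-N-methylpropanamide to give ethyl 2,4-dimethyl-3,5-dioxoheptanoate F1. DBU closes it to 6-ethyl-4-hydroxy-3,5-dimethyl-2H-pyran-2-one F2, and MeOTf gives 6-ethyl-2-methoxy-3,5-dimethyl-4H-pyran-4-one F3. In parallel, iodide 32 is converted by t-BuLi and then DMF into (2Z,4E,6E,8R,9S)-9-{[tert-butyl(dimethyl)silyl]oxy}-2,4,6,8-tetramethylundeca-2,4,6-trienal F4. F3 is deprotonated at the ethyl CH2 with LiN(SiMe3)2 and added to F4 to give 6-[(4Z,6E,8E,10R,11S)-11-{[tert-butyl(dimethyl)silyl]oxy}-3-hydroxy-4,6,8,10-tetramethyltrideca-4,6,8-trien-2-yl]-2-methoxy-3,5-dimethyl-4H-pyran-4-one F5. MsCl/Et3N converts F5 into 6-[(4Z,6E,8E,10R,11S)-11-{[tert-butyl(dimethyl)silyl]oxy}-4,6,8,10-tetramethyl-3-[(methylsulfonyl)oxy]trideca-4,6,8-trien-2-yl]-2-methoxy-3,5-dimethyl-4H-pyran-4-one F6. DBU eliminates F6 to the E alkene, which is tetraene 33; 33 is heated in PhMe and the product separated as in step 17 to give 34.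

Step 17 (Suzuki coupling and ring closure). Possible failures are slow coupling of the hindered (Z)-iodide, loss of the pyranonyl boronate under base, or a competing [1,7]-hydrogen shift if the triene has to be heated for long. A loss that cannot be avoided is that only about half of the cyclised material has the needed ring configuration. The fallback sets out from 32 and 10 and comes back at 33. It reverses the roles of the two fragments and works without base or boron. Iodide 32 is treated with t-BuLi (Et2O, −78 °C) and Me3SnCl to give tert-butyl(dimethyl){[(3S,4R,5E,7E,9Z)-4,6,8-trimethyl-10-(trimethylstannyl)undeca-5,7,9-trien-3-yl]oxy}silane F7. F7 undergoes Stille coupling with iodide 10 (Pd2(dba)3, AsPh3, CuI, DMF, rt) to give 33, which closes on gentle warming and gives 34 after the same separation.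

Step 18 (selective epoxidation). Possible failures are attack at the other ring alkene or at the side-chain alkene, a facial preference of the ketone opposite to that of the substrate (the enantiomeric ketone is then tried first), or loss of the vinyl oxirane in the two steps that follow. The fallback sets out from 34 and comes back to the route at the target 37. It moves the epoxidation to the very end and relies on substrate control alone, so that the vinyl oxirane never meets fluoride or the periodinane. 34 is desilylated with Bu4NF to 6-[(1R,6S)-6-[(2E,4R,5S)-5-hydroxy-4-methylhept-2-en-2-yl]-1,3,5-trimethylcyclohexa-2,4-dien-1-yl]-2-methoxy-3,5-dimethyl-4H-pyran-4-one F8. F8 is oxidised with Dess–Martin periodinane and NaHCO3 to 2-methoxy-3,5-dimethyl-6-[(1R,6S)-1,3,5-trimethyl-6-[(2E,4R)-4-methyl-5-oxohept-2-en-2-yl]cyclohexa-2,4-dien-1-yl]-4H-pyran-4-one F9. F9 is epoxidised with dimethyldioxirane (1.0 equiv, acetone, −40 °C), which attacks the more accessible diene double bond anti to both ring substituents, while the side-chain alkene is now inductively deactivated by the β-carbonyl group; this gives 37 directly.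

## Further compounds

F1 | step 5 | ethyl 2,4-dimethyl-3,5-dioxoheptanoate (stereoisomer mixture) | CCOC(=O)C(C)C(=O)C(C)C(=O)CC
F2 | step 5 | 6-ethyl-4-hydroxy-3,5-dimethyl-2H-pyran-2-one | CCC1=C(C)C(O)=C(C)C(=O)O1
F3 | step 5 | 6-ethyl-2-methoxy-3,5-dimethyl-4H-pyran-4-one | CCc1oc(OC)c(C)c(=O)c1C
F4 | step 5 | (2Z,4E,6E,8R,9S)-9-{[tert-butyl(dimethyl)silyl]oxy}-2,4,6,8-tetramethylundeca-2,4,6-trienal | CC[C@H](O[Si](C)(C)C(C)(C)C)[C@H](C)/C=C(\C)/C=C(\C)/C=C(/C)C=O
F5 | step 5 | 6-[(4Z,6E,8E,10R,11S)-11-{[tert-butyl(dimethyl)silyl]oxy}-3-hydroxy-4,6,8,10-tetramethyltrideca-4,6,8-trien-2-yl]-2-methoxy-3,5-dimethyl-4H-pyran-4-one (mixture at the two new centres) | CC[C@H](O[Si](C)(C)C(C)(C)C)[C@H](C)/C=C(\C)/C=C(\C)/C=C(/C)C(O)C(C)c1oc(OC)c(C)c(=O)c1C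
F6 | step 5 | 6-[(4Z,6E,8E,10R,11S)-11-{[tert-butyl(dimethyl)silyl]oxy}-4,6,8,10-tetramethyl-3-[(methylsulfonyl)oxy]trideca-4,6,8-trien-2-yl]-2-methoxy-3,5-dimethyl-4H-pyran-4-one (mixture at the two new centres) | CC[C@H](O[Si](C)(C)C(C)(C)C)[C@H](C)/C=C(\C)/C=C(\C)/C=C(/C)C(OS(C)(=O)=O)C(C)c1oc(OC)c(C)c(=O)c1C
F7 | step 17 | tert-butyl(dimethyl){[(3S,4R,5E,7E,9Z)-4,6,8-trimethyl-10-(trimethylstannyl)undeca-5,7,9-trien-3-yl]oxy}silane | CC[C@H](O[Si](C)(C)C(C)(C)C)[C@H](C)/C=C(\C)/C=C(\C)/C=C(/C)\[Sn](C)(C)C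
F8 | step 18 | 6-[(1R,6S)-6-[(2E,4R,5S)-5-hydroxy-4-methylhept-2-en-2-yl]-1,3,5-trimethylcyclohexa-2,4-dien-1-yl]-2-methoxy-3,5-dimethyl-4H-pyran-4-one | CC[C@H](O)[C@H](C)/C=C(\C)[C@H]1C(C)=CC(C)=C[C@@]1(C)c1oc(OC)c(C)c(=O)c1C
F9 | step 18 | 2-methoxy-3,5-dimethyl-6-[(1R,6S)-1,3,5-trimethyl-6-[(2E,4R)-4-methyl-5-oxohept-2-en-2-yl]cyclohexa-2,4-dien-1-yl]-4H-pyran-4-one | CCC(=O)[C@H](C)/C=C(\C)[C@H]1C(C)=CC(C)=C[C@@]1(C)c1oc(OC)c(C)c(=O)c1C
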